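A small charge of reagent, 0.200 M, less than the 0.400 M of second substrate beside it, has to serve the starting material as well, and I wanted to know how much of the target made from it survives a further attack by the same reagent.

| setting | noon | winter | spring | dusk |
|---|---|---|---|---|
| starting material | 0.20 M | 0.20 M | 0.20 M | 0.20 M |
| reagent | 0.200 M | 0.200 M | 0.200 M | 0.200 M |
| second substrate | 0.400 M | 0.400 M | 0.400 M | 0.400 M |
| protic impurity | 0.100 M | 0.100 M | 0.100 M | 0.100 M |
| temperature | 55 °C | 105 °C |  | 80 °C |
| time | 40 min | 40 min | 40 min | 40 min |
| remark |  |  | at 55 °C until 30 min, from then on at 105 °C |  |

    starting material + reagent ⇌ target (K1 = 2.7 M⁻¹, k1 = 0.86 M⁻¹ min⁻¹, Ea1 = 57.0 kJ mol⁻¹, ΔH1 = −10.0 kJ mol⁻¹)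
    starting material + protic impurity → quenched substrate (k2 = 0.18 M⁻¹ min⁻¹, Ea2 = 64.0 kJ mol⁻¹)
    reagent + target → over-reaction product (k3 = 0.26 M⁻¹ min⁻¹, Ea3 = 67.0 kJ mol⁻¹)
    second substrate ⇌ dormant form (K4 = 0.63, k4 = 0.065 min⁻¹, Ea4 = 114 kJ mol⁻¹, ΔH4 = −81.0 kJ mol⁻¹)
    second substrate + reagent ⇌ second product (K5 = 1.3 M⁻¹, k5 = 3.2 M⁻¹ min⁻¹, Ea5 = 50.0 kJ mol⁻¹, ΔH5 = −56.0 kJ mol⁻¹)
    (constants at 80 °C)

- the constants hold at 80 °C; other temperatures follow from the activation energies and enthalpies

* the flask with the highest share of target in all that became target or over-reaction product ("all alike" if they lie within 1.5 percentage points) (noon / winter / spring / dusk / all alike)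
* share of target in all that became target or over-reaction product, noon
* share of target in all that became target or over-reaction product, winter
* share of target in all that became target or over-reaction product, spring
* share of target in all that became target or over-reaction product, dusk

I began with noon, held at 55 °C, where the over-reaction rate constant falls to 0.0457 M⁻¹ min⁻¹ and the equilibrium constant for pairing second substrate with reagent rises to 5.56 M⁻¹. The forward rate constant of that pairing becomes 0.874 M⁻¹ min⁻¹, so in noon the pairing takes about 2.86 min, far shorter than the 40 min of the run, and I treated it as an equilibrium, setting the dormant form aside. The quadratic gave 0.122 M of second product in noon, which leaves c(reagent) at 0.0785 M. At that level over-reaction is pseudo-first-order in target, and a target in noon lives 279 min on average. If target stood for the whole run, the over-reaction product made per target would be the run time over that lifetime, 0.144, and the share would be one over one plus this ratio, 87.4%.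

I was ready to commit to that, but the free reagent was the weak link, since the target holds reagent too. With the raised equilibrium constant 3.50 M⁻¹, target in noon comes to about 0.0431 M. Taking this from the reagent and solving again lowered c(reagent) to 0.0586 M. This gave the overrun number, the run time counted in target lifetimes against the reagent, 0.107, and a noon share of 90.3%.

For the other flasks I committed to a ranking and to no share. The over-reaction step speeds up by a factor of 26 between the two extreme temperatures, and with 1.18 M⁻¹ min⁻¹ in the heat, the last hot stretch of spring outweighs its cold stretch. Lending each flask the free reagent of noon, I ranked them and got noon on top.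

The forecast named noon, with 90.5% for noon, 7.6% for winter, 31.5% for spring and 41% for dusk. Its grounds began with the second substrate pairing quickly with the reagent, “tying up reagent”, so that target stood as a near-equilibrium pool.

The simulation gave noon as the highest, with 90.7% for noon, 8.10% for winter, 31.3% for spring and 40.4% for dusk, so the forecast held, and in dusk it stood 0.60 percentage points from the result.

The noon flask read 1.60% over-reaction product against 15.7% target, both as parts of the starting material charged, a ratio of 0.102 beside my overrun number of 0.107. Spring read at 10 min was still in its cold stretch, with the charges of noon, so I scaled the overrun number with time to 0.0267, which gave a share of 97.4%. That spring flask read 97.6%, with target at 11.8% of the starting material charged.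

The constants are invented; no experiment stands behind them.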